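## Retrosynthetic overview
1. The target is cut at C3–C12′ into two molecules of one enantiomer of suberosenone. The forward reaction is a Michael addition of the C3 enolate to the exocyclic enone, which sets C3 and C1′.
2. The α-methylene ketone of suberosenone comes from a regiospecific C1 enolate and CH2=NMe2+. That enolate comes from reductive cleavage of the C1–C10 bond of a cyclopropyl ketone.
3. The cyclopropyl ketone comes from an intramolecular arene–alkene meta-photocycloaddition of a p-silyloxyaryl/prenyl substrate. This step forms C4–C5, C10–C11 and C1–C9.
4. The arene comes from Robinson annulation and aromatisation of (S)-citronellal with methyl vinyl ketone. The C8 stereocentre is purchased.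
5. Ring order: a sacrificial benzene ring first. One photochemical step then forms the cyclohexane, both cyclopentanes and a cyclopropane. The cyclopropane is opened, and the monomer is dimerised.

**Locants used for all polycycles:** C12H2=C1–C2(=O)–C3–C4–C5–C6–C7–C8(CH3)–C9. C9 is also bonded to C1, C4 and C10. C10 is bonded to C11(CH3)2, which is bonded to C5. Primed locants refer to the saturated-ketone half of 12.

**Assumption:** the SMILES shows both halves with the same absolute configuration, so 12 is treated as a homodimer of 11.

## Route

**Step 1**
Reactants: 1 (S)-(–)-citronellal, (3S)-3,7-dimethyloct-6-enal; 2 methyl vinyl ketone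
Product: 3, 2-[(2S)-6-methylhept-5-en-2-yl]-5-oxohexanal (about 1:1 at C2)
Conditions: 2 (1.5 equiv), Et2NSiMe3 (20 mol %), MeCN, reflux
Reagents that add atoms: methyl vinyl ketone, C=CC(C)=O
Why: This is an amine (enamine)-catalysed Michael addition of an unmodified aldehyde to an enone; the new α-centre forms unselectively but is erased in step 4, and the purchased centre is β to the CHO and cannot epimerise.

**Step 2**
Reactants: 3
Product: 4, 4-[(2S)-6-methylhept-5-en-2-yl]cyclohex-2-en-1-one (C4 epimers)
Conditions: aq KOH, n-Bu4NOH (cat.), THF–Et2O, reflux
Reagents that add atoms: none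
Why: This intramolecular aldol condensation is the second half of a Robinson annulation, in which the methyl-ketone enolate closes the six-membered ring onto the aldehyde and water is lost.

**Step 3**
Reactants: 4
Product: 5, 2-(tert-butyldimethylsilyloxy)-5-[(2S)-6-methylhept-5-en-2-yl]cyclohexa-1,3-diene (C5 epimers)
Conditions: TBSOTf, Et3N, CH2Cl2, 0 °C
Reagents that add atoms: TBSOTf, CC(C)(C)[Si](C)(C)OS(=O)(=O)C(F)(F)F
Why: Soft enolisation and O-silylation of a cyclohexenone gives the cross-conjugated silyl dienol ether; any linear dienol ether isomer converges in step 4, and the isolated trisubstituted alkene is inert.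

**Step 4**
Reactants: 5
Product: 6, tert-butyldimethyl{4-[(2S)-6-methylhept-5-en-2-yl]phenoxy}silane
Conditions: DDQ (1.1 equiv), 2,4,6-collidine, benzene, rt
Reagents that add atoms: none
Why: In this DDQ dehydrogenative aromatisation, hydride abstraction gives a silyloxy-stabilised arenium ion that loses H+ faster than the hindered TBS group, which leaves C8 as the only stereocentre.

**Step 5**
Reactants: 6
Product: 7, (1R,4R,5S,8S,9S,10R)-2-(TBSO)-1,10-cyclo-12-norquadr-2-ene. This is the suberosenone skeleton without C12, with an extra C1–C10 bond (cis-fused cyclopropane C1–C9–C10) and a C2(OTBS)=C3 enol ether.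
Conditions: hν (254 nm, quartz), cyclohexane (5 mM), Ar, rt, stopped at about 80 % conversion
Reagents that add atoms: none
Why: Proposed new method: this is a tether-centred (2,6-mode) intramolecular arene–alkene meta-photocycloaddition on a para-silyloxy arene carrying a trisubstituted alkene, a substrate pattern on which the reaction has not been shown. Mechanism: the S1 arene/alkene exciplex bonds C5 to one ortho carbon (C4) and C11 to the other (C10), giving a bicyclo[3.2.1]octenyl diyl that is δ+ at alkyl-bearing C9 and δ– at the allyl termini C1 and C3. Mode selection: OTBS sits on the allyl node in this mode but on a δ– terminus in either 1,3-mode, and its own preferred mode cannot be reached with a three-atom tether; a donor arene with a donor alkene also disfavours ortho addition. Cyclopropane closure: C9–C1 is the only feasible collapse, because C9–C3 closure would trans-fuse the new cyclohexane onto the cyclopropane. Stereocontrol: C8 directs the face, since the benzylic H eclipses the C10–H ortho position and the CH3 turns away from the tether (minimal A1,3 strain), which sets C9, C4 and C5 (plus transient C1 and C10) in one event. The closest known reaction type is the tethered arene–alkene meta-photocycloaddition used for cedrane and triquinane skeletons.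

**Step 6**
Reactants: 7
Product: 8, (1R,4S,5S,8S,9S,10R)-1,10-cyclo-12-norquadran-2-one (cyclopropyl ketone)
Conditions: TBAF, AcOH (1:1), THF, 0 °C
Reagents that add atoms: none
Why: Buffered fluoride cleavage of the silyl enol ether gives the ketone by protonation at C3, which creates no stereocentre and leaves the cyclopropyl ketone intact.

**Step 7**
Reactants: 8; 9 Eschenmoser's salt (N,N-dimethylmethyleneiminium iodide)
Product: 10, 1-(dimethylaminomethyl)-12-norquadran-2-one, (4S,5S,8S,9S), C1 epimers inconsequential
Conditions: Li, NH3(l)–THF, –78 to –33 °C; isoprene; evaporate NH3; THF; 9 (4 equiv), –78 °C to rt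
Reagents that add atoms: Eschenmoser's salt, C=[N+](C)C.[I-]
Why: Dissolving-metal cleavage of the cyclopropyl ketone breaks C1–C10, the bond that lies perpendicular to ring P and overlaps the C=O π system, so C10 becomes CH2 and a regiospecific C1 lithium enolate forms that is trapped in situ in a Mannich reaction (Stork-type reductive enolate trapping).

**Step 8**
Reactants: 10
Product: 11, suberosenone, (4S,5S,8S,9S)
Conditions: MeI, Et2O, rt; then DBU, CH2Cl2, 0 °C; used at once
Reagents that add atoms: none (the CH3 from MeI leaves as NMe3)
Why: Quaternisation followed by E1cB (Hofmann-type) elimination of the Mannich base can only give the exocyclic C1=C12 alkene, because C9 is quaternary.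

**Step 9**
Reactants: 11 (2 molecules)
Product: 12, target, (3R,4R,5S,8S,9S,1′S,4′S,5′S,8′S,9′S)
Conditions: LiHMDS (0.50 equiv relative to total 11), THF–DMPU, –78 °C: half of 11 is added to the base, then the other half; –78 to –50 °C; quench at –78 °C with pre-cooled AcOH/THF; neutral work-up
Reagents that add atoms: none
Why: In this intermolecular Michael addition, C3 is the only enolisable site and its cross-conjugated enolate attacks the unhindered C12′H2 on the convex face of ring P (cis to H4, anti to the gem-dimethyl bridge), giving 3R; the resulting neopentyl C1′ enolate is too hindered to propagate or close onto C12, and it is protonated kinetically on the face away from the axial C8′ methyl, giving 1′S.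

## Compound list
| No. | Name | SMILES | Role |
|---|---|---|---|
| 1 | (S)-citronellal | C[C@@H](CCC=C(C)C)CC=O | starting material |
| 2 | methyl vinyl ketone | C=CC(C)=O | starting material |
| 3 | 2-[(2S)-6-methylhept-5-en-2-yl]-5-oxohexanal | CC(=O)CCC(C=O)[C@@H](C)CCC=C(C)C | intermediate |
| 4 | 4-[(2S)-6-methylhept-5-en-2-yl]cyclohex-2-enone | O=C1C=CC(CC1)[C@@H](C)CCC=C(C)C | intermediate |
| 5 | 2-TBSO-5-alkylcyclohexa-1,3-diene | CC(C)=CCC[C@H](C)C1CC=C(O[Si](C)(C)C(C)(C)C)C=C1 | intermediate |
| 6 | p-(TBSO)aryl prenyl substrate | CC(C)=CCC[C@H](C)c1ccc(O[Si](C)(C)C(C)(C)C)cc1 | intermediate |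
| 7 | meta-photoadduct (silyl enol ether) | CC(C)(C)[Si](C)(C)OC1=C[C@H]2[C@@H]3CC[C@H](C)[C@]24[C@H]1[C@@H]4C3(C)C | intermediate |
| 8 | cyclopropyl ketone | O=C1C[C@H]2[C@@H]3CC[C@H](C)[C@]24[C@H]1[C@@H]4C3(C)C | intermediate |
| 9 | Eschenmoser's salt | C=[N+](C)C.[I-] | starting material |
| 10 | C1 Mannich base | CN(C)CC1C(=O)C[C@H]2[C@@H]3CC[C@H](C)[C@]12CC3(C)C | intermediate |
| 11 | suberosenone | C=C1C(=O)C[C@H]2[C@@H]3CC[C@H](C)[C@]12CC3(C)C | intermediate |
| 12 | target | C=C1C(=O)[C@H](C[C@@H]2C(=O)C[C@H]3[C@@H]4CC[C@H](C)[C@]23CC4(C)C)[C@H]2[C@@H]3CC[C@H](C)[C@]12CC3(C)C | target |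

**Total steps:** 9. **Longest linear sequence:** 9. The route is a homodimerisation, so there is no second branch.

## Steps most likely to fail
1. **Step 5 (the proposed new step).**
   - Risks: low quantum efficiency, competing 1,3-mode or ortho adducts, and only modest facial selectivity.
   - Fallback (known chemistry only): abandon the arene and build C9 by tandem radical cyclisation. A cyclohexanone derived from (S)-carvone would carry a CMe2CH2Br arm at C5 and a protected propargylic-alcohol arm at C4. It is converted to the N-aziridinyl imine and treated with Bu3SnH/AIBN. This gives a 5-exo (C10 to C9) then 5-exo-dig (C9 to C1) closure that installs the exocyclic methylene. Deprotection and oxidation then give 11.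
2. **Step 9.**
   - Risks: oligomerisation, a second Michael closure of C1′ onto C12, 1,2-addition, or protonation to the (likely more stable) C1′ epimer.
   - Fallback: a Mukaiyama–Michael union. Half of 11 is converted to its 2-silyloxydiene (TBSOTf, Et3N) and coupled with 11 under catalytic TBSOTf or TiCl4 at –78 °C. The C1′=C2′ silyl enol ether is isolated and protonated in a separate, tunable step. This separates C–C bond formation from the setting of C1′.
3. **Step 7.**
   - Risks: enolate equilibration to C3, incomplete trapping at the neopentyl C1, and over-reduction.
   - Fallback: polar homoconjugate opening of 8 with TMSI (CH2Cl2, –78 °C), which gives the C10 iodide and the C1=C2 TMS enol ether. A Mukaiyama–Mannich reaction with 9 follows. Radical deiodination (Bu3SnH) is then carried out before the step 8 elimination.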